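**Retrosynthetic overview**

1. The aryl allyl ether is made last, by Mitsunobu union of the allylic alcohol of the terpenoid half with 4-hydroxy-5-methylcoumarin; the pyranone ring of the coumarin is built separately by carbonate condensation of 2'-hydroxy-6'-methylacetophenone.
2. The cyclohexanone ring (C1 ketone, C2 CMe2, C3 stereocentre, C4 carbon bearing the exocyclic methylene, C5, C6) is closed at C4–C5. The enabling feature is that the ketone C1 with its α- and β-methylene carbons C6 and C5 is the retron of a 1-substituted cyclopropanol (a ketone homoenolate), while C4 is the substituted carbon of a 1,1-disubstituted alkene and can be carried as a 2-bromoalkene. A palladium-catalysed ring-opening cross-coupling then makes the ring, the ketone and the methylene group in one operation.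
3. The temporary cyclopropane comes from a Kulinkovich reaction of a methyl ester; before that the side chain is attached by hydroboration of a vinyl group and B-alkyl Suzuki coupling with an (E)-iodobutenyl silyl ether.
4. The only stereocentre (C3) and the neighbouring quaternary carbon C2 arise together in an iridium-catalysed asymmetric allylic alkylation of a 4-bromopentadienyl carbonate with the silyl ketene acetal of methyl isobutyrate.
5. Ring order: pyranone of the coumarin (separate branch), cyclopropane (temporary), cyclohexanone (key step).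

Key step: step 10

Assumption: the facial preference known for cyclometalated iridium phosphoramidite catalysts with aryl-, alkyl- and dienyl-substituted allyl carbonates is taken to hold for the 1-bromovinyl-substituted allyl unit; L* denotes the antipode of O,O'-(1,1'-binaphthalene-2,2'-diyl) N,N-bis(1-phenylethyl)phosphoramidite that this preference assigns to the (3S) product (its mirror image would give the enantiomer).

**Route**

Step 1
Reactants: 1 acrolein (prop-2-enal)
Product: 3 2-bromoprop-2-enal, via 2,3-dibromopropanal 2 (not isolated)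
Conditions: Br2 (1.0 equiv), CH2Cl2, −78 °C; then Et3N (1.05 equiv), −78 → 0 °C; used at once as a cold solution
Reagents that add atoms: bromine BrBr
Why: Bromine adds across the enal C=C and triethylamine then removes HBr from the α-bromo aldehyde by an E1cB elimination, the usual bromination–dehydrobromination route to 2-bromoacrolein, which is used directly because it polymerises on storage.

Step 2
Reactants: 3 2-bromoprop-2-enal; 4 methyl (triphenylphosphoranylidene)acetate
Product: 5 methyl (2E)-4-bromopenta-2,4-dienoate
Conditions: CH2Cl2, 0 °C → rt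
Reagents that add atoms: none
Why: Wittig olefination with a stabilised ylide, which reacts at the aldehyde carbonyl and should give the (E)-enoate under thermodynamic control of the oxaphosphetane stage while the alkenyl bromide is inert.

Step 3
Reactants: 5 methyl (2E)-4-bromopenta-2,4-dienoate
Product: 6 (2E)-4-bromopenta-2,4-dien-1-ol
Conditions: i-Bu2AlH (DIBAL-H, 2.2 equiv), CH2Cl2, −78 °C; aqueous potassium sodium tartrate work-up
Reagents that add atoms: none
Why: i-Bu2AlH reduces the conjugated ester in a 1,2 sense to the allylic alcohol at low temperature (ester reduction with an aluminium hydride) and leaves the bromodiene and the (E) geometry untouched.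

Step 4
Reactants: 6 (2E)-4-bromopenta-2,4-dien-1-ol
Product: 7 (2E)-4-bromopenta-2,4-dien-1-yl methyl carbonate
Conditions: ClCO2Me, pyridine, CH2Cl2, 0 °C
Reagents that add atoms: methyl chloroformate COC(Cl)=O
Why: Acylation of the primary allylic alcohol with a chloroformate (carbonate formation) installs the leaving group that also serves as the internal source of methoxide in the next step.

Step 5
Reactants: 7 (2E)-4-bromopenta-2,4-dien-1-yl methyl carbonate; 8 [(1-methoxy-2-methylprop-1-en-1-yl)oxy]trimethylsilane
Product: 9 methyl (3S)-4-bromo-3-ethenyl-2,2-dimethylpent-4-enoate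
Conditions: [Ir(cod)Cl]2 (2 mol%), L* (4 mol%; catalyst cyclometalated beforehand with n-PrNH2), THF, rt
Reagents that add atoms: none
Why: Iridium-catalysed asymmetric allylic alkylation, in which the cyclometalated iridium phosphoramidite ionises the carbonate to a π-allyl complex, the liberated methoxide desilylates 8, and the ester enolate attacks the substituted allyl terminus anti to the metal, so that the branched product with the quaternary carbon next to the new tertiary centre should form and the chiral ligand sets its (S) configuration.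

Step 6
Reactants: 10 but-2-yn-1-ol
Product: 11 tert-butyl(but-2-yn-1-yloxy)dimethylsilane
Conditions: TBSCl, imidazole, DMF, rt
Reagents that add atoms: tert-butyldimethylsilyl chloride CC(C)(C)[Si](C)(C)Cl
Why: Standard silylation of a primary alcohol (silyl ether protection) gives an ether that survives the organozirconium, borane, Grignard and palladium steps that follow.

Step 7
Reactants: 11 tert-butyl(but-2-yn-1-yloxy)dimethylsilane
Product: 13 tert-butyl{[(2E)-3-iodobut-2-en-1-yl]oxy}dimethylsilane, via alkenylzirconocene chloride 12 (not isolated)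
Conditions: Cp2Zr(H)Cl (2.0 equiv), THF, 50 °C; then I2, THF, 0 °C
Reagents that add atoms: iodine II
Why: Syn hydrozirconation of the internal alkyne under equilibrating conditions (excess Cp2Zr(H)Cl and heat) should place zirconium on the less hindered methyl-bearing carbon remote from the silyloxymethyl group, and iodinolysis with retention then gives the (E)-alkenyl iodide (hydrozirconation–iodination).

Step 8
Reactants: 9 methyl (3S)-4-bromo-3-ethenyl-2,2-dimethylpent-4-enoate; 13 tert-butyl{[(2E)-3-iodobut-2-en-1-yl]oxy}dimethylsilane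
Product: 15 methyl (3S,6E)-3-(1-bromoethenyl)-8-{[tert-butyl(dimethyl)silyl]oxy}-2,2,6-trimethyloct-6-enoate, via B-alkyl-9-BBN adduct 14 (not isolated)
Conditions: 9-BBN (1.1 equiv), THF, 0 °C → rt; then 13 (1.2 equiv), PdCl2(dppf) (5 mol%), AsPh3 (10 mol%), Cs2CO3 (3 equiv), DMF/H2O, rt
Reagents that add atoms: none
Why: 9-BBN adds its boron only to the terminal carbon of the monosubstituted vinyl group (the bromoalkene is electron-poor and 1,1-disubstituted and the ester is inert), and the B-alkyl Suzuki–Miyaura coupling then occurs at the alkenyl iodide of 13, which undergoes oxidative addition to zerovalent palladium far faster than the hindered alkenyl bromide, with retention of the (E) geometry and with the borane kept as the limiting partner.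

Step 9
Reactants: 15 methyl (3S,6E)-3-(1-bromoethenyl)-8-{[tert-butyl(dimethyl)silyl]oxy}-2,2,6-trimethyloct-6-enoate
Product: 16 1-[(3S,6E)-3-(1-bromoethenyl)-8-{[tert-butyl(dimethyl)silyl]oxy}-2,6-dimethyloct-6-en-2-yl]cyclopropan-1-ol
Conditions: EtMgBr (3.2 equiv, slow addition), Ti(OiPr)4 (0.5 equiv), THF, 0 °C → rt; aq. NH4Cl
Reagents that add atoms: ethylmagnesium bromide CC[Mg]Br
Why: Kulinkovich cyclopropanation, in which the titanacyclopropane formed from two ethyl groups acts as a 1,2-dicarbanion toward the ester carbonyl and gives the 1-substituted cyclopropanol, while the silyl ether, the trisubstituted alkene, the alkenyl bromide and the stereocentre are not involved.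

Step 10
Reactants: 16 1-[(3S,6E)-3-(1-bromoethenyl)-8-{[tert-butyl(dimethyl)silyl]oxy}-2,6-dimethyloct-6-en-2-yl]cyclopropan-1-ol
Product: 17 (3R)-3-[(3E)-5-{[tert-butyl(dimethyl)silyl]oxy}-3-methylpent-3-en-1-yl]-2,2-dimethyl-4-methylidenecyclohexan-1-one
Conditions: Pd(OAc)2 (10 mol%), XPhos (20 mol%), Cs2CO3 (2 equiv), toluene, 80 °C
Reagents that add atoms: none
Why: Zerovalent palladium inserts into the C–Br bond of the 1-bromoethenyl group, carbonate-assisted exchange gives a divalent palladium cyclopropoxide, and strain-releasing β-carbon elimination opens the three-membered ring to a palladium homoenolate held in a seven-membered palladacycle, from which C(sp2)–C(sp3) reductive elimination forms the C4–C5 bond. The closest known reaction type is the palladium-catalysed ring-opening cross-coupling of cyclopropanols with aryl and alkenyl halides, including ring-forming intramolecular cases. The cyclohexanone ring is closed by reductive elimination from the seven-membered palladacycle (formally a 6-exo closure onto the alkenyl carbon); in the same event the ketone is unmasked and the exocyclic methylene is placed regiospecifically, because the double bond never leaves the former bromoalkene. No stereocentre is created: C3 is a spectator that is not α to the new carbonyl (C2 is quaternary), so its configuration is retained, and the descriptor changes from S to R only because bromine is lost. The selectivity needed is reductive elimination over β-hydride elimination of the homoenolate (which would give an acyclic enone and a debrominated diene); it should be secured by the bulky biaryl phosphine, by the intramolecular setting and by the gem-dimethyl group at C2, which favours the folded palladacycle, while the two cyclopropane CH2 groups are equivalent so that ring opening has no regiochemical issue.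

Step 11
Reactants: 17 (3R)-3-[(3E)-5-{[tert-butyl(dimethyl)silyl]oxy}-3-methylpent-3-en-1-yl]-2,2-dimethyl-4-methylidenecyclohexan-1-one
Product: 18 (3R)-3-[(3E)-5-hydroxy-3-methylpent-3-en-1-yl]-2,2-dimethyl-4-methylidenecyclohexan-1-one
Conditions: HF·pyridine, pyridine, THF, 0 °C → rt
Reagents that add atoms: none
Why: Fluoride-mediated cleavage of the silyl ether (desilylation) under buffered conditions frees the primary allylic alcohol without isomerising the exocyclic alkene or enolising the ketone.

Step 12
Reactants: 19 1-(2-hydroxy-6-methylphenyl)ethan-1-one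
Product: 20 4-hydroxy-5-methyl-2H-chromen-2-one
Conditions: NaH (3 equiv), diethyl carbonate (excess), toluene, 110 °C; then aq. HCl
Reagents that add atoms: diethyl carbonate CCOC(=O)OCC
Why: Claisen-type C-acylation of the acetophenone enolate by the carbonate followed by lactonisation onto the phenoxide gives the 4-hydroxycoumarin (carbonate condensation and cyclisation), the ortho methyl group ending at C5.

Step 13
Reactants: 18 (3R)-3-[(3E)-5-hydroxy-3-methylpent-3-en-1-yl]-2,2-dimethyl-4-methylidenecyclohexan-1-one; 20 4-hydroxy-5-methyl-2H-chromen-2-one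
Product: 21 4-{[(2E)-5-[(1R)-2,2-dimethyl-6-methylidene-3-oxocyclohexyl]-3-methylpent-2-en-1-yl]oxy}-5-methyl-2H-chromen-2-one
Conditions: PPh3, DIAD, THF, 0 °C → rt
Reagents that add atoms: none
Why: Mitsunobu redox condensation, in which the acidic vinylogous carboxylic acid hydroxyl of 20 is alkylated on oxygen by the alkoxyphosphonium ion of the primary allylic alcohol in an SN2 process that should preserve the (E) alkene and leave the ketone and the stereocentre untouched.

**Compound list**

1 | acrolein (prop-2-enal) | C=CC=O | starting material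
2 | 2,3-dibromopropanal | O=CC(Br)CBr | intermediate
3 | 2-bromoprop-2-enal | C=C(Br)C=O | intermediate
4 | methyl (triphenylphosphoranylidene)acetate | COC(=O)C=P(c1ccccc1)(c1ccccc1)c1ccccc1 | starting material
5 | methyl (2E)-4-bromopenta-2,4-dienoate | COC(=O)/C=C/C(Br)=C | intermediate
6 | (2E)-4-bromopenta-2,4-dien-1-ol | OC/C=C/C(Br)=C | intermediate
7 | (2E)-4-bromopenta-2,4-dien-1-yl methyl carbonate | COC(=O)OC/C=C/C(Br)=C | intermediate
8 | [(1-methoxy-2-methylprop-1-en-1-yl)oxy]trimethylsilane | COC(O[Si](C)(C)C)=C(C)C | starting material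
9 | methyl (3S)-4-bromo-3-ethenyl-2,2-dimethylpent-4-enoate | COC(=O)C(C)(C)[C@@H](C(Br)=C)C=C | intermediate
10 | but-2-yn-1-ol | CC#CCO | starting material
11 | tert-butyl(but-2-yn-1-yloxy)dimethylsilane | CC#CCO[Si](C)(C)C(C)(C)C | intermediate
12 | chlorobis(cyclopentadienyl)[(2E)-4-{[tert-butyl(dimethyl)silyl]oxy}but-2-en-2-yl]zirconium (cyclopentadienyl rings drawn σ-bonded) | C/C(=C\CO[Si](C)(C)C(C)(C)C)[Zr](Cl)(C1C=CC=C1)C1C=CC=C1 | intermediate
13 | tert-butyl{[(2E)-3-iodobut-2-en-1-yl]oxy}dimethylsilane | C/C(I)=C\CO[Si](C)(C)C(C)(C)C | intermediate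
14 | methyl (3S)-5-(9-borabicyclo[3.3.1]nonan-9-yl)-3-(1-bromoethenyl)-2,2-dimethylpentanoate | COC(=O)C(C)(C)[C@@H](C(Br)=C)CCB1C2CCCC1CCC2 | intermediate
15 | methyl (3S,6E)-3-(1-bromoethenyl)-8-{[tert-butyl(dimethyl)silyl]oxy}-2,2,6-trimethyloct-6-enoate | COC(=O)C(C)(C)[C@@H](C(Br)=C)CC/C(C)=C/CO[Si](C)(C)C(C)(C)C | intermediate
16 | 1-[(3S,6E)-3-(1-bromoethenyl)-8-{[tert-butyl(dimethyl)silyl]oxy}-2,6-dimethyloct-6-en-2-yl]cyclopropan-1-ol | OC1(CC1)C(C)(C)[C@@H](C(Br)=C)CC/C(C)=C/CO[Si](C)(C)C(C)(C)C | intermediate
17 | (3R)-3-[(3E)-5-{[tert-butyl(dimethyl)silyl]oxy}-3-methylpent-3-en-1-yl]-2,2-dimethyl-4-methylidenecyclohexan-1-one | C=C1CCC(=O)C(C)(C)[C@@H]1CC/C(C)=C/CO[Si](C)(C)C(C)(C)C | intermediate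
18 | (3R)-3-[(3E)-5-hydroxy-3-methylpent-3-en-1-yl]-2,2-dimethyl-4-methylidenecyclohexan-1-one | C=C1CCC(=O)C(C)(C)[C@@H]1CC/C(C)=C/CO | intermediate
19 | 1-(2-hydroxy-6-methylphenyl)ethan-1-one | CC(=O)c1c(C)cccc1O | starting material
20 | 4-hydroxy-5-methyl-2H-chromen-2-one | Cc1cccc2oc(=O)cc(O)c12 | intermediate
21 | 4-{[(2E)-5-[(1R)-2,2-dimethyl-6-methylidene-3-oxocyclohexyl]-3-methylpent-2-en-1-yl]oxy}-5-methyl-2H-chromen-2-one | C=C1CCC(=O)C(C)(C)[C@@H]1CC/C(C)=C/COc1cc(=O)oc2cccc(C)c12 | target

**Step count and risks**

Total steps: 13. Longest linear sequence: 10 steps (steps 1–5, 8–11 and 13).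

Steps most likely to fail:

1. Step 5 (iridium-catalysed allylic alkylation). The enolate may attack the wrong allyl terminus (linear product or the remote end of the bromodiene), iridium may insert into the alkenyl C–Br bond, or facial discrimination may be insufficient with this unusual allyl substituent. The fallback sets out from 6 and comes back at 9. Alcohol 6 is acylated with isobutyryl chloride and pyridine to (2E)-4-bromopenta-2,4-dien-1-yl 2-methylpropanoate F1. An Ireland–Claisen rearrangement (LiN(i-Pr)2, Me3SiCl, THF, −78 → 50 °C) then passes through the silyl ketene acetal F2 and the rearranged trimethylsilyl ester F3, neither isolated. The [3,3] shift joins the isobutyrate α-carbon to C3 of the dienyl unit and leaves exactly the vinyl and 1-bromovinyl pair; aqueous work-up gives racemic 4-bromo-3-ethenyl-2,2-dimethylpent-4-enoic acid F4. Methylation (Me3SiCHN2, MeOH/toluene) gives the racemic methyl ester F5, and preparative chromatography on a chiral stationary phase delivers 9.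

2. Step 10 (ring-opening cross-coupling). β-Hydride elimination of the palladium homoenolate may outrun reductive elimination; oxidative addition at the hindered bromoalkene may be slow enough for base-induced opening of the cyclopropanol to an ethyl ketone to compete; palladium hydride may shift the exocyclic double bond into the ring. The fallback sets out from 15 and comes back at 17, forming the same C4–C5 bond by an intramolecular B-alkyl Suzuki coupling. Ester 15 is reduced with i-Bu2AlH to (3S,6E)-3-(1-bromoethenyl)-8-{[tert-butyl(dimethyl)silyl]oxy}-2,2,6-trimethyloct-6-en-1-ol F6 and oxidised with Dess–Martin periodinane to the corresponding aldehyde F7. Addition of CH2=CHMgBr gives (5S,8E)-5-(1-bromoethenyl)-10-{[tert-butyl(dimethyl)silyl]oxy}-4,4,8-trimethyldeca-1,8-dien-3-ol F8 as both carbinol epimers, which is inconsequential. Hydroboration with 9-BBN (2.2 equiv) gives the B-alkyl borane O-borinate F9, not isolated, and PdCl2(dppf), AsPh3 and Cs2CO3 in DMF/H2O at 50 °C close the ring to (3R)-3-[(3E)-5-{[tert-butyl(dimethyl)silyl]oxy}-3-methylpent-3-en-1-yl]-2,2-dimethyl-4-methylidenecyclohexan-1-ol F10. Dess–Martin oxidation gives 17.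

3. Step 9 (Kulinkovich reaction). Insertion of the very hindered, neopentyl-type ester carbonyl into the titanacyclopropane may be slow, leaving room for reduction of the alkenyl bromide by low-valent titanium or for simple ethyl addition. The fallback sets out from 15 and comes back at 16. Ester 15 is treated with Me3SiCH2Li (pentane/THF, 0 °C) to give (4S,7E)-4-(1-bromoethenyl)-9-{[tert-butyl(dimethyl)silyl]oxy}-3,3,7-trimethyl-1-(trimethylsilyl)non-7-en-2-one F11, not isolated, which is protodesilylated with methanol to the methyl ketone (4S,7E)-4-(1-bromoethenyl)-9-{[tert-butyl(dimethyl)silyl]oxy}-3,3,7-trimethylnon-7-en-2-one F12. Kinetic enolisation and silylation (LiN(i-Pr)2, Me3SiCl, THF, −78 °C) give the trimethylsilyl enol ether F13. Simmons–Smith cyclopropanation of this electron-rich alkene (Et2Zn, CH2I2, CH2Cl2, 0 °C) gives the trimethylsilyloxycyclopropane F14, and K2CO3 in methanol releases 16.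

Further compounds
F1 | step 5 | (2E)-4-bromopenta-2,4-dien-1-yl 2-methylpropanoate | CC(C)C(=O)OC/C=C/C(Br)=C
F2 | step 5 | ({1-[(2E)-4-bromopenta-2,4-dien-1-yl]oxy-2-methylprop-1-en-1-yl}oxy)trimethylsilane | CC(C)=C(O[Si](C)(C)C)OC/C=C/C(Br)=C
F3 | step 5 | trimethylsilyl 4-bromo-3-ethenyl-2,2-dimethylpent-4-enoate (racemic) | C[Si](C)(C)OC(=O)C(C)(C)C(C(Br)=C)C=C
F4 | step 5 | 4-bromo-3-ethenyl-2,2-dimethylpent-4-enoic acid (racemic) | OC(=O)C(C)(C)C(C(Br)=C)C=C
F5 | step 5 | methyl 4-bromo-3-ethenyl-2,2-dimethylpent-4-enoate (racemic) | COC(=O)C(C)(C)C(C(Br)=C)C=C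
F6 | step 10 | (3S,6E)-3-(1-bromoethenyl)-8-{[tert-butyl(dimethyl)silyl]oxy}-2,2,6-trimethyloct-6-en-1-ol | OCC(C)(C)[C@@H](C(Br)=C)CC/C(C)=C/CO[Si](C)(C)C(C)(C)C
F7 | step 10 | (3S,6E)-3-(1-bromoethenyl)-8-{[tert-butyl(dimethyl)silyl]oxy}-2,2,6-trimethyloct-6-enal | O=CC(C)(C)[C@@H](C(Br)=C)CC/C(C)=C/CO[Si](C)(C)C(C)(C)C
F8 | step 10 | (5S,8E)-5-(1-bromoethenyl)-10-{[tert-butyl(dimethyl)silyl]oxy}-4,4,8-trimethyldeca-1,8-dien-3-ol (both C3 epimers) | C=CC(O)C(C)(C)[C@@H](C(Br)=C)CC/C(C)=C/CO[Si](C)(C)C(C)(C)C
F9 | step 10 | B-alkyl-9-BBN O-borinate from F8 | B1(C2CCCC1CCC2)CCC(OB1C2CCCC1CCC2)C(C)(C)[C@@H](C(Br)=C)CC/C(C)=C/CO[Si](C)(C)C(C)(C)C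
F10 | step 10 | (3R)-3-[(3E)-5-{[tert-butyl(dimethyl)silyl]oxy}-3-methylpent-3-en-1-yl]-2,2-dimethyl-4-methylidenecyclohexan-1-ol (both C1 epimers) | C=C1CCC(O)C(C)(C)[C@@H]1CC/C(C)=C/CO[Si](C)(C)C(C)(C)C
F11 | step 9 | (4S,7E)-4-(1-bromoethenyl)-9-{[tert-butyl(dimethyl)silyl]oxy}-3,3,7-trimethyl-1-(trimethylsilyl)non-7-en-2-one | C[Si](C)(C)CC(=O)C(C)(C)[C@@H](C(Br)=C)CC/C(C)=C/CO[Si](C)(C)C(C)(C)C
F12 | step 9 | (4S,7E)-4-(1-bromoethenyl)-9-{[tert-butyl(dimethyl)silyl]oxy}-3,3,7-trimethylnon-7-en-2-one | CC(=O)C(C)(C)[C@@H](C(Br)=C)CC/C(C)=C/CO[Si](C)(C)C(C)(C)C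
F13 | step 9 | {[(4S,7E)-4-(1-bromoethenyl)-9-{[tert-butyl(dimethyl)silyl]oxy}-3,3,7-trimethylnona-1,7-dien-2-yl]oxy}trimethylsilane | C=C(O[Si](C)(C)C)C(C)(C)[C@@H](C(Br)=C)CC/C(C)=C/CO[Si](C)(C)C(C)(C)C
F14 | step 9 | {1-[(3S,6E)-3-(1-bromoethenyl)-8-{[tert-butyl(dimethyl)silyl]oxy}-2,6-dimethyloct-6-en-2-yl]cyclopropoxy}trimethylsilane | C[Si](C)(C)OC1(CC1)C(C)(C)[C@@H](C(Br)=C)CC/C(C)=C/CO[Si](C)(C)C(C)(C)C
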